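The plan cuts the C2–C3 bond of the dihydrofuran ring and treats the cyclohexenone ring as a dearomatised resorcinol. In the key step a cobalt-bound carbene radical at C3, released from an ortho-alkoxybenzaldehyde tosylhydrazone, abstracts hydrogen from C2 and closes the five-membered ring, setting C2. It exploits the C2–H bond, weakened by ring oxygen O1 and held 1,5 to C3 through O1–C7a=C3a. The precursor is a flat aryl ether of the side-chain tertiary alcohol, made from geranylacetone by asymmetric epoxidation (C1'). Birch dearomatisation then unveils the vinylogous ester; enolate hydroxylation at C5 and oxidation of the terminal methyl group finish the synthesis.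

Key step: step 4

Numbering: core atoms are O1, C2, C3, C3a, C4–C7, C7a as in the benzofuranone; C1' is the side-chain carbinol carbon. The target is (2S, 1'S, 5R) with both chain alkenes E.
Assumption: for the lanthanum/BINOL catalyst (step 1) and the cobalt porphyrin (step 4) the antipode that gives the drawn isomer is used; both antipodes of each are accessible.

Step 1
Reactants: 1 (E)-geranylacetone
Product: 2 (2S)-2-[(3E)-4,8-dimethylnona-3,7-dien-1-yl]-2-methyloxirane
Conditions: Me3S(O)Cl, NaH, THF, reflux (ylide solution); then 1, LaLi3(binaphthoxide)3 (5 mol%, BINOL antipode that gives the S epoxide), tris(2,4,6-trimethoxyphenyl)phosphine oxide (5 mol%), 5 Å MS, THF, rt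
Reagents that add atoms: trimethylsulfoxonium chloride, C[S+](C)(C)=O.[Cl-] (delivers CH2 through its ylide)
Why: Catalytic asymmetric Corey–Chaykovsky epoxidation, in which the La/Li/BINOL complex binds the methyl ketone and the sulfoxonium ylide and delivers CH2 to one carbonyl face, setting C1' (S); the isolated alkenes are inert to the ylide.

Step 2
Reactants: 2 (2S)-2-[(3E)-4,8-dimethylnona-3,7-dien-1-yl]-2-methyloxirane; 3 2-bromo-6-hydroxybenzaldehyde
Product: 4 2-bromo-6-{[(2S,5E)-2-hydroxy-2,6,10-trimethylundeca-5,9-dien-1-yl]oxy}benzaldehyde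
Conditions: K2CO3 (0.5 equiv), DMF, 90 °C
Reagents that add atoms: none
Why: Base-mediated SN2 opening of the 2,2-disubstituted epoxide by the phenoxide at the unhindered CH2 terminus; the C–O bond at the quaternary carbon is not broken, so C1' is retained.

Step 3
Reactants: 4 2-bromo-6-{[(2S,5E)-2-hydroxy-2,6,10-trimethylundeca-5,9-dien-1-yl]oxy}benzaldehyde
Product: 5 N'-[(E)-(2-bromo-6-{[(2S,5E)-2-hydroxy-2,6,10-trimethylundeca-5,9-dien-1-yl]oxy}phenyl)methylidene]-4-methylbenzenesulfonohydrazide
Conditions: TsNHNH2, MeOH, rt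
Reagents that add atoms: p-toluenesulfonyl hydrazide, Cc1ccc(cc1)S(=O)(=O)NN
Why: Condensation of the aldehyde with tosylhydrazide gives the bench-stable hydrazone, the precursor of the diazo compound (Bamford–Stevens manifold).

Step 4
Reactants: 5 the tosylhydrazone
Product: 7 (2S,5E)-2-[(2S)-4-bromo-2,3-dihydro-1-benzofuran-2-yl]-6,10-dimethylundeca-5,9-dien-2-ol, via aryldiazomethane 6 (not isolated)
Conditions: Cs2CO3 (2 equiv), Co(P*) (2 mol%; P* = 5,15-bis(3,5-di-tert-butylphenyl)-10,20-bis{2,6-bis[(2,2-dimethylcyclopropane)carboxamido]phenyl}porphyrinate, one antipode; divalent cobalt), 1,4-dioxane, 50 °C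
Reagents that add atoms: none
Why: Cs2CO3 deprotonates 5, the salt loses sulfinate (Bamford–Stevens) to give diazo compound 6, and divalent cobalt in the porphyrin activates 6 with loss of N2 to an alpha-cobalt benzyl radical at C3 (a trivalent-cobalt carbene radical), which abstracts hydrogen from C2 through a six-membered 1,5-HAT transition state (C3–C3a–C7a–O1–C2–H); the alpha-alkoxy radical at C2 then substitutes at C3, forming C2–C3 and returning divalent cobalt. The closest known reaction type is the cobalt-porphyrin metalloradical 1,5-C–H alkylation of aryldiazomethanes generated in situ from ortho-heteroatom-substituted benzaldehyde tosylhydrazones, together with the related ruthenium-porphyrin carbene insertion that gives 2,3-dihydrobenzofurans. The dihydrofuran ring closes in a 5-exo-tet radical substitution. The new stereocenter C2 is fixed in this C–C bond-forming event inside the chiral cavity of the D2-symmetric amidoporphyrin (catalyst control, with the ligand antipode matched to the existing (S)-C1' center; a C2 epimer would be a diastereomer removable by chromatography). Site selectivity is needed and is secured by design: C2–H is the only C–H bond 1,5 to C3, because the second ortho position carries Br instead of a methoxy group whose C–H bonds would compete, and O1 makes C2–H the weakest bond within reach. Chemoselectivity over the two trisubstituted alkenes and the free tertiary OH rests on the preference of the carbene radical for intramolecular hydrogen abstraction over addition to hindered alkenes or O–H insertion.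

Step 5
Reactants: 7 (2S,5E)-2-[(2S)-4-bromo-2,3-dihydro-1-benzofuran-2-yl]-6,10-dimethylundeca-5,9-dien-2-ol
Product: 8 (2S,5E)-2-[(2S)-4-methoxy-2,3-dihydro-1-benzofuran-2-yl]-6,10-dimethylundeca-5,9-dien-2-ol
Conditions: CuI (10 mol%), 3,4,7,8-tetramethyl-1,10-phenanthroline (20 mol%), Cs2CO3 (2 equiv), MeOH/toluene, 110 °C (sealed tube)
Reagents that add atoms: methanol, CO
Why: Ullmann-type copper-catalysed C–O coupling of the aryl bromide with methanol installs the second resorcinol oxygen (the future C4=O) only after the C–H functionalisation; the tertiary alcohol cannot reach C4 and stays free.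

Step 6
Reactants: 8 (2S,5E)-2-[(2S)-4-methoxy-2,3-dihydro-1-benzofuran-2-yl]-6,10-dimethylundeca-5,9-dien-2-ol
Product: 10 (2S)-2-[(2S,5E)-2-hydroxy-6,10-dimethylundeca-5,9-dien-2-yl]-3,5,6,7-tetrahydro-1-benzofuran-4(2H)-one, via bis-enol-ether diene 9 (not isolated)
Conditions: Li, NH3(l), THF, t-BuOH, −78 °C; NH4Cl; then 1 M HCl, THF, 0 °C to rt
Reagents that add atoms: water, O
Why: Birch reduction of the 2-alkyl resorcinol diether protonates C3a and C6 to give the 1,4-diene 9 (isolated trisubstituted alkenes are inert), and dilute acid hydrolyses the methyl enol ether to the C4 ketone while the cyclic enol ether moves into conjugation (C3a=C7a), unveiling the vinylogous ester with C2 and C1' untouched.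

Step 7
Reactants: 10 (2S)-2-[(2S,5E)-2-hydroxy-6,10-dimethylundeca-5,9-dien-2-yl]-3,5,6,7-tetrahydro-1-benzofuran-4(2H)-one
Product: 11 (2S,5R)-5-hydroxy-2-[(2S,5E)-2-hydroxy-6,10-dimethylundeca-5,9-dien-2-yl]-3,5,6,7-tetrahydro-1-benzofuran-4(2H)-one
Conditions: NaHMDS (2.3 equiv), THF, −78 °C; (1S)-(+)-(10-camphorsulfonyl)oxaziridine (1.5 equiv), −78 to −40 °C; NH4Cl
Reagents that add atoms: (1S)-(+)-(10-camphorsulfonyl)oxaziridine, O=S1(=O)C[C@@]23CC[C@@H](C2(C)C)C[C@]34ON14
Why: Kinetic deprotonation of the vinylogous ester at the alpha' carbon C5 (the tertiary alcohol rides as its alkoxide) and electrophilic enolate hydroxylation by the enantiopure N-sulfonyloxaziridine, which alone controls C5 (reagent control; 5R is expected for the (+)-reagent by analogy with 1-tetralone-type enolates, and the antipode is available should the sense be reversed); the alkenes are inert to this oxidant.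

Step 8
Reactants: 11 (2S,5R)-5-hydroxy-2-[(2S,5E)-2-hydroxy-6,10-dimethylundeca-5,9-dien-2-yl]-3,5,6,7-tetrahydro-1-benzofuran-4(2H)-one
Product: 12 (2S,5R)-2-[(2S,5E,9E)-2,11-dihydroxy-6,10-dimethylundeca-5,9-dien-2-yl]-5-hydroxy-3,5,6,7-tetrahydro-1-benzofuran-4(2H)-one
Conditions: SeO2 (0.3 equiv), t-BuOOH (3 equiv), salicylic acid (0.1 equiv), CH2Cl2, 0 °C to rt
Reagents that add atoms: selenium dioxide, O=[Se]=O (catalytic oxygen donor); tert-butyl hydroperoxide, CC(C)(C)OO (stoichiometric oxidant)
Why: Riley allylic oxidation in its catalytic form (ene reaction, then [2,3]-sigmatropic shift of the allylseleninic acid) attacks the most electron-rich and least hindered alkene, the terminal isopropylidene, at its E-methyl group to give the (E)-allylic alcohol; any over-oxidised aldehyde 13 is carried into step 9.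

Step 9
Reactants: 12 (2S,5R)-2-[(2S,5E,9E)-2,11-dihydroxy-6,10-dimethylundeca-5,9-dien-2-yl]-5-hydroxy-3,5,6,7-tetrahydro-1-benzofuran-4(2H)-one
Product: 13 (2E,6E,10S)-10-hydroxy-10-[(2S,5R)-5-hydroxy-4-oxo-2,3,4,5,6,7-hexahydro-1-benzofuran-2-yl]-2,6-dimethylundeca-2,6-dienal
Conditions: TEMPO (0.1 equiv), PhI(OAc)2 (1.1 equiv), CH2Cl2, rt
Reagents that add atoms: none
Why: Oxoammonium (TEMPO) oxidation is selective for the primary allylic alcohol over the secondary alpha-ketol and the tertiary alcohol and stops at the aldehyde.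

Step 10
Reactants: 13 (2E,6E,10S)-10-hydroxy-10-[(2S,5R)-5-hydroxy-4-oxo-2,3,4,5,6,7-hexahydro-1-benzofuran-2-yl]-2,6-dimethylundeca-2,6-dienal
Product: 14 (2E,6E,10S)-10-hydroxy-10-[(2S,5R)-5-hydroxy-4-oxo-2,3,4,5,6,7-hexahydro-1-benzofuran-2-yl]-2,6-dimethylundeca-2,6-dienoic acid
Conditions: NaClO2, NaH2PO4, 2-methyl-2-butene, t-BuOH/H2O, 0 °C to rt
Reagents that add atoms: sodium chlorite, [Na+].[O-]Cl=O
Why: Pinnick oxidation converts the enal into the acid without touching the alkene geometry, the alcohols or the vinylogous ester, with 2-methyl-2-butene scavenging HOCl.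

Compound list
1 | (E)-geranylacetone, (5E)-6,10-dimethylundeca-5,9-dien-2-one | CC(=O)CC/C=C(\C)CCC=C(C)C | starting material
2 | (2S)-2-[(3E)-4,8-dimethylnona-3,7-dien-1-yl]-2-methyloxirane | C[C@@]1(CO1)CC/C=C(\C)CCC=C(C)C | intermediate
3 | 2-bromo-6-hydroxybenzaldehyde | O=Cc1c(O)cccc1Br | starting material
4 | 2-bromo-6-{[(2S,5E)-2-hydroxy-2,6,10-trimethylundeca-5,9-dien-1-yl]oxy}benzaldehyde | O=Cc1c(Br)cccc1OC[C@@](C)(O)CC/C=C(\C)CCC=C(C)C | intermediate
5 | N'-[(E)-(2-bromo-6-{[(2S,5E)-2-hydroxy-2,6,10-trimethylundeca-5,9-dien-1-yl]oxy}phenyl)methylidene]-4-methylbenzenesulfonohydrazide | Cc1ccc(cc1)S(=O)(=O)N/N=C/c1c(Br)cccc1OC[C@@](C)(O)CC/C=C(\C)CCC=C(C)C | intermediate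
6 | 1-bromo-2-(diazomethyl)-3-{[(2S,5E)-2-hydroxy-2,6,10-trimethylundeca-5,9-dien-1-yl]oxy}benzene | [N-]=[N+]=Cc1c(Br)cccc1OC[C@@](C)(O)CC/C=C(\C)CCC=C(C)C | intermediate (not isolated)
7 | (2S,5E)-2-[(2S)-4-bromo-2,3-dihydro-1-benzofuran-2-yl]-6,10-dimethylundeca-5,9-dien-2-ol | C/C(=C\CC[C@](C)(O)[C@@H]1Cc2c(Br)cccc2O1)CCC=C(C)C | intermediate
8 | (2S,5E)-2-[(2S)-4-methoxy-2,3-dihydro-1-benzofuran-2-yl]-6,10-dimethylundeca-5,9-dien-2-ol | C/C(=C\CC[C@](C)(O)[C@@H]1Cc2c(OC)cccc2O1)CCC=C(C)C | intermediate
9 | (2S,5E)-2-[(2S)-4-methoxy-2,3,3a,6-tetrahydro-1-benzofuran-2-yl]-6,10-dimethylundeca-5,9-dien-2-ol (both C3a epimers) | C/C(=C\CC[C@](C)(O)[C@@H]1CC2C(OC)=CCC=C2O1)CCC=C(C)C | intermediate (not isolated)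
10 | (2S)-2-[(2S,5E)-2-hydroxy-6,10-dimethylundeca-5,9-dien-2-yl]-3,5,6,7-tetrahydro-1-benzofuran-4(2H)-one | C/C(=C\CC[C@](C)(O)[C@@H]1CC2=C(CCCC2=O)O1)CCC=C(C)C | intermediate
11 | (2S,5R)-5-hydroxy-2-[(2S,5E)-2-hydroxy-6,10-dimethylundeca-5,9-dien-2-yl]-3,5,6,7-tetrahydro-1-benzofuran-4(2H)-one | C/C(=C\CC[C@](C)(O)[C@@H]1CC2=C(CC[C@@H](O)C2=O)O1)CCC=C(C)C | intermediate
12 | (2S,5R)-2-[(2S,5E,9E)-2,11-dihydroxy-6,10-dimethylundeca-5,9-dien-2-yl]-5-hydroxy-3,5,6,7-tetrahydro-1-benzofuran-4(2H)-one | C/C(=C\CC[C@](C)(O)[C@@H]1CC2=C(CC[C@@H](O)C2=O)O1)CC/C=C(\C)CO | intermediate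
13 | (2E,6E,10S)-10-hydroxy-10-[(2S,5R)-5-hydroxy-4-oxo-2,3,4,5,6,7-hexahydro-1-benzofuran-2-yl]-2,6-dimethylundeca-2,6-dienal | C/C(=C\CC[C@](C)(O)[C@@H]1CC2=C(CC[C@@H](O)C2=O)O1)CC/C=C(\C)C=O | intermediate
14 | (2E,6E,10S)-10-hydroxy-10-[(2S,5R)-5-hydroxy-4-oxo-2,3,4,5,6,7-hexahydro-1-benzofuran-2-yl]-2,6-dimethylundeca-2,6-dienoic acid | C/C(=C\CC[C@](C)(O)[C@@H]1CC2=C(CC[C@@H](O)C2=O)O1)CC/C=C(\C)C(=O)O | target

Total step count: 10. Longest linear sequence: 10 steps (1 to 14).

Steps most likely to fail

Step 4. Hydrogen abstraction from the neopentyl-type C2–H next to the quaternary C1' may be slower than bimolecular decay of the diazo compound (azine or stilbene formation). The catalyst cavity may also discriminate the two C2 hydrogens poorly. The fallback sets out from 2 and comes back at 8; it makes C2–C3 by carbonyl addition and closes the ring at O1–C7a instead. Epoxide 2 is opened by hydroxide at its CH2 group (KOH, DMSO/H2O, 100 °C) to (2S,5E)-2,6,10-trimethylundeca-5,9-diene-1,2-diol F1. Parikh–Doering oxidation of the primary alcohol (SO3·pyridine, DMSO, iPr2NEt) gives (2S,5E)-2-hydroxy-2,6,10-trimethylundeca-5,9-dienal F2, which has no epimerisable hydrogen. (2-Bromo-6-methoxybenzyl)zinc bromide F3, made from commercial 2-bromo-6-methoxybenzyl bromide with Zn dust and LiCl in THF, adds to F2 (MgCl2, THF, 0 °C). This addition is expected to be only weakly selective, so the product (2S,3S,6E)-1-(2-bromo-6-methoxyphenyl)-3,7,11-trimethyldodeca-6,10-diene-2,3-diol F4 is separated from its C2 epimer by chromatography. Intramolecular Ullmann etherification of the less hindered secondary alcohol (CuI, 1,10-phenanthroline, Cs2CO3, toluene, 110 °C) closes the five-membered ring with retention at C2 and gives 8, bypassing steps 2 to 5.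

Step 7. The oxaziridine may deliver oxygen to both faces of the flat enolate, because C2 and C1' are too remote to help; the enolate may also add to the sulfonimine by-product. The fallback sets out from 10 and comes back at 11. Mn(OAc)3 (trivalent manganese) in benzene at reflux acetoxylates the alpha' position to (2S)-2-[(2S,5E)-2-hydroxy-6,10-dimethylundeca-5,9-dien-2-yl]-4-oxo-2,3,4,5,6,7-hexahydro-1-benzofuran-5-yl acetate F5 as both C5 epimers. A lipase chosen by screening (for example Burkholderia cepacia lipase, phosphate buffer pH 7/toluene, 30 °C) hydrolyses only the 5R acetate to 11. Chromatography then separates 11 from the unreacted (2S,5S)-2-[(2S,5E)-2-hydroxy-6,10-dimethylundeca-5,9-dien-2-yl]-4-oxo-2,3,4,5,6,7-hexahydro-1-benzofuran-5-yl acetate F6.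

Step 8. The ene reaction may also attack the internal trisubstituted alkene or the allylic positions C3 and C7 of the vinylogous ester, or it may stall at low conversion. The fallback sets out from 11 and comes back at 13. Cross-metathesis of the terminal isopropylidene group with excess methacrolein (second-generation Hoveyda–Grubbs catalyst, CH2Cl2, 40 °C) exchanges the CMe2 terminus for C(CH3)CHO with E geometry, the internal alkene being the more hindered partner. It gives 13 directly, so no new compound is made (F0) and step 9 is bypassed.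

Further compounds
F1 | step 4 | (2S,5E)-2,6,10-trimethylundeca-5,9-diene-1,2-diol | OC[C@@](C)(O)CC/C=C(\C)CCC=C(C)C
F2 | step 4 | (2S,5E)-2-hydroxy-2,6,10-trimethylundeca-5,9-dienal | O=C[C@@](C)(O)CC/C=C(\C)CCC=C(C)C
F3 | step 4 | (2-bromo-6-methoxybenzyl)zinc bromide | COc1cccc(Br)c1C[Zn]Br
F4 | step 4 | (2S,3S,6E)-1-(2-bromo-6-methoxyphenyl)-3,7,11-trimethyldodeca-6,10-diene-2,3-diol | C/C(=C\CC[C@](C)(O)[C@@H](O)Cc1c(Br)cccc1OC)CCC=C(C)C
F5 | step 7 | (2S)-2-[(2S,5E)-2-hydroxy-6,10-dimethylundeca-5,9-dien-2-yl]-4-oxo-2,3,4,5,6,7-hexahydro-1-benzofuran-5-yl acetate (both C5 epimers) | C/C(=C\CC[C@](C)(O)[C@@H]1CC2=C(CCC(OC(C)=O)C2=O)O1)CCC=C(C)C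
F6 | step 7 | (2S,5S)-2-[(2S,5E)-2-hydroxy-6,10-dimethylundeca-5,9-dien-2-yl]-4-oxo-2,3,4,5,6,7-hexahydro-1-benzofuran-5-yl acetate | C/C(=C\CC[C@](C)(O)[C@@H]1CC2=C(CC[C@H](OC(C)=O)C2=O)O1)CCC=C(C)C
F0 | step 8 | none | none
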